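## The problem

Compound 17 is a macrocyclic bis(bibenzyl). Four benzene rings are closed into a 19-membered ring by two diaryl ether oxygens (A–O–B and C–O–D) and two ethano bridges (B–CH2CH2–C and D–CH2CH2–A). Ring A (C1 OMe, C4 bridge to ring D, C6 ether oxygen to ring B) and ring C (C1 bridge to ring B, C4 OH, C5 ether oxygen to ring D) share one 1,2,4-pattern and differ only as OMe versus OH. Ring B is para-linked and ring D meta-linked. The molecule has no stereocentre and no double bond, so no element can or need control another; the task is one of oxygen differentiation, regiochemistry and ring closure. The OMe of ring A and the OH of ring C must be told apart from the first step, because a late, unselective ether cleavage could not distinguish them. The free phenol of ring C sits on an electron-rich, oxidation-prone ring and should stay masked to the end. Any intermediate carrying an aryl halide, an aldehyde or a benzyl ether also restricts how the ethano bridges are made, since hydrogenation of stilbene or tolane precursors would threaten all three. The feature that opens the key step is that C1 and C6 of ring A are ortho: a formyl group at C1 makes a fluoride at C6 electrophilic toward a phenoxide, and a Dakin oxidation afterwards turns that same formyl carbon position into the oxygen of the methoxy group.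

## Retrosynthesis

**End game (17 back to 13).** The ring C hydroxyl is kept as a benzyl ether until the last step, so 17 comes from 16 by hydrogenolysis, when nothing else reducible is left. The methyl group of 16 is placed on the ring A phenol 15. Phenol 15 is the Dakin product of macrocyclic aldehyde 13, by oxygen insertion into the C1–CHO bond and methanolysis of formate 14. This order keeps the two oxygens distinct throughout: the ring C oxygen is benzylated from the first starting material, and the ring A oxygen does not exist until after ring closure.

**Ring closure (13 back to 12).** The bond cut is ring A C6–O of the A–O–B ether. Of the four ring bonds that could be made last, this is the only one where the target's own substitution supplies activation. The precursor 12 is acyclic, carries one free phenol (ring B) and one activated aryl fluoride (ring A), and needs no metal in the closing step. The forward reaction must favour ring closure over chain growth, which calls for high dilution, and the aldehyde must survive carbonate base.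

**D–A bridge (12 back to 8 and 9).** Phenol 12 is unmasked from its tetrahydropyranyl ether 11. In 11 the bond between ring A C4 and the adjacent CH2 is cut, which leads to styrene 8 and commercial 4-bromo-2-fluorobenzaldehyde 9. Forward, hydroboration of 8 to alkylborane 10 and B-alkyl Suzuki–Miyaura coupling deliver the saturated bridge directly. A Sonogashira or Wittig construction would require hydrogenating an alkyne or stilbene in the presence of the aryl fluoride, the aldehyde and the benzyl ether; the borane route avoids any such reduction. The borane is formed before the aldehyde enters the flask.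

**Vinyl handle (8 back to 7).** The vinyl group of 8 is placed on the aryl chloride 7 by Suzuki–Miyaura vinylation. The chlorine on ring D is chosen because it stays silent in the preceding palladium step and is then activated by a dialkylbiarylphosphine ligand.

**B–C bridge (7 back to 4 and 5).** The same tactic is used a second time. The bond between ring B and its CH2 is cut to give styrene 4 and commercial 2-(4-bromophenoxy)tetrahydro-2H-pyran 5, joined through alkylborane 6. The tetrahydropyranyl group is stable to base, borane and palladium, and is orthogonal to the benzyl ether on ring C. PdCl2(dppf) inserts into the C–Br bond of 5 but not into the C–Cl bond of ring D.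

**C–O–D ether (4 back to 1 and 2).** Styrene 4 is the methylenation product of aldehyde 3. Aldehyde 3 is cut at the O–ring D bond into commercial 4-(benzyloxy)-3-hydroxybenzaldehyde 1 and 1-chloro-3-iodobenzene 2, joined by an Ullmann coupling that uses only the iodide. All four building blocks (1, 2, 5, 9) are commercial, and the sequence is linear.

## Roads not taken

**Alternative 1: Friedel–Crafts macroacylation.** The cut is the bond between ring A C4 and the bridge carbon. The open-chain arylacetic acid A1 (ring A a plain 2-aryloxyanisole, ring C hydroxyl as mesylate) would be activated with (CF3CO)2O/H3PO4 and acylate C4–H of ring A to give macrocyclic ketone A2.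
- Merits: a C–C bond is formed with no halide or boron handle, the methoxy group is present from the start, and no Dakin or methylation is needed after closure.
- Weak points: C4 (para to OMe) must beat C5 (para to the aryloxy group) and the positions ortho to oxygen on ring B, and each wrong site gives a different ring. Acylium ions at high dilution also oligomerise readily. The ketone must then be reduced to CH2 and the mesylate cleaved with strong base.
- Comparison: this road is superior in atom economy of the closing step and spends nothing on an activating group. The chosen plan offers instead a closure with exactly one electrophilic carbon and one nucleophile, so regiochemistry is not in question.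

**Alternative 2: thiamacrocycle and Stevens ring contraction.** The cut is the central C–C bond of the D–A bridge. A 20-membered dibenzyl sulfide A3 would be S-methylated (Me3OBF4) and deprotonated (KOt-Bu). The sulfonium ylide would undergo a [1,2]-shift to the 19-membered methylthio compound A4 (racemic at the new benzylic carbon), and reductive desulfurisation would then give the ethano bridge.
- Merits: sulfide formation from a benzylic thiolate and a benzylic halide is among the most dependable macrocyclisations, probably more dependable than an SNAr driven only by a formyl group. Either ylide regioisomer converges after desulfurisation, and the stereocentre is erased.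
- Weak points: the [2,3]-Sommelet–Hauser shift onto ring D or ring A competes and does not converge. Two benzylic handles and both diaryl ethers must be built before closure, so the closing step does no constructive work on the skeleton. Three operations follow ring formation.
- Comparison: the chosen plan forms the second diaryl ether and the ring in one step and needs no sulfur chemistry.

**Alternative 3: oxidative phenol coupling.** The cut is the O–C5 bond of the C–O–D ether. Tl(NO3)3 (trivalent thallium) would oxidise the 3,5-dibromo-4-hydroxyphenyl ring C of the open bis(bibenzyl) A5. The ring D phenol oxygen would attack a bromine-bearing ortho carbon, and zinc work-up would give the monobromo macrocycle A6, which needs only hydrodebromination to reach the target.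
- Merits: the endgame is the shortest of all and needs no protecting group, a clear advantage over the three steps after closure in the chosen plan.
- Weak points: the reagent is stoichiometric and highly toxic. The unhalogenated ring D phenol and the electron-rich ring A are themselves oxidisable. Closures of this kind are typically low-yielding and hard to scale.
- Comparison: the chosen plan is longer after ring closure but relies on closed-shell, site-defined reactivity throughout.

Key step: step 7

Assumption: the tetrahydropyranyl acetal carbon of 5, 7, 8, 10 and 11 is carried as a racemate and is the only stereocentre in the route (removed in step 6); the macrocycles are taken to be conformationally mobile, without isolable atropisomers.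

## Route

Step 1
Reactants: 1 4-(benzyloxy)-3-hydroxybenzaldehyde; 2 1-chloro-3-iodobenzene
Product: 3 4-(benzyloxy)-3-(3-chlorophenoxy)benzaldehyde
Conditions: CuI (10 mol %), picolinic acid (20 mol %), K3PO4, DMSO, 80 °C
Reagents that add atoms: none
Why: Ullmann-type copper-catalysed O-arylation; the picolinic acid system is suited to ortho-substituted phenols, and the C–I bond reacts far faster than C–Cl, so the chlorine is kept as a handle. The aldehyde is non-enolisable and tolerates phosphate base.

Step 2
Reactants: 3 4-(benzyloxy)-3-(3-chlorophenoxy)benzaldehyde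
Product: 4 1-(benzyloxy)-2-(3-chlorophenoxy)-4-ethenylbenzene
Conditions: Ph3PCH3Br, KOt-Bu, THF, 0 °C to rt
Reagents that add atoms: methyltriphenylphosphonium bromide, C[P+](c1ccccc1)(c1ccccc1)c1ccccc1.[Br-]
Why: Wittig methylenation of an aromatic aldehyde with the unstabilised ylide; the aryl chloride, benzyl ether and diaryl ether are inert to it.

Step 3
Reactants: 4 1-(benzyloxy)-2-(3-chlorophenoxy)-4-ethenylbenzene; 5 2-(4-bromophenoxy)tetrahydro-2H-pyran (racemic)
Product: 7 2-(4-{2-[4-(benzyloxy)-3-(3-chlorophenoxy)phenyl]ethyl}phenoxy)tetrahydro-2H-pyran (racemic), via B-alkyl-9-BBN adduct 6 (not isolated)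
Conditions: 9-BBN, THF, 0 °C to rt; then 5, PdCl2(dppf) (5 mol %; dppf = 1,1'-bis(diphenylphosphino)ferrocene), 3 M aq. K3PO4, DMF, 60 °C
Reagents that add atoms: 9-borabicyclo[3.3.1]nonane (9-BBN), B1C2CCCC1CCC2 (its boron unit is held in 6 only; it gives one hydrogen to 7)
Why: Anti-Markovnikov hydroboration of the styrene, then B-alkyl Suzuki–Miyaura coupling, forms the saturated B–C bridge without any hydrogenation. PdCl2(dppf) inserts into the C–Br bond of 5 and leaves the ring D chloride untouched; the acetal and benzyl ether are stable to aqueous base.

Step 4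
Reactants: 7 2-(4-{2-[4-(benzyloxy)-3-(3-chlorophenoxy)phenyl]ethyl}phenoxy)tetrahydro-2H-pyran (racemic)
Product: 8 2-(4-{2-[4-(benzyloxy)-3-(3-ethenylphenoxy)phenyl]ethyl}phenoxy)tetrahydro-2H-pyran (racemic)
Conditions: CH2=CHBpin, Pd(OAc)2 (5 mol %), SPhos (2-dicyclohexylphosphino-2',6'-dimethoxybiphenyl, 10 mol %), K3PO4, 1,4-dioxane/H2O, 90 °C
Reagents that add atoms: 4,4,5,5-tetramethyl-2-vinyl-1,3,2-dioxaborolane, C=CB1OC(C)(C)C(C)(C)O1
Why: Suzuki–Miyaura vinylation; the electron-rich, bulky dialkylbiarylphosphine allows zerovalent palladium to insert into the unactivated aryl chloride, and excess boronate with aqueous base keeps cross-coupling ahead of Heck-type consumption of the styrene.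

Step 5
Reactants: 8 2-(4-{2-[4-(benzyloxy)-3-(3-ethenylphenoxy)phenyl]ethyl}phenoxy)tetrahydro-2H-pyran (racemic); 9 4-bromo-2-fluorobenzaldehyde
Product: 11 4-{2-[3-(2-(benzyloxy)-5-{2-[4-(tetrahydro-2H-pyran-2-yloxy)phenyl]ethyl}phenoxy)phenyl]ethyl}-2-fluorobenzaldehyde (racemic), via B-alkyl-9-BBN adduct 10 (not isolated)
Conditions: 9-BBN, THF, 0 °C to rt; 3 M aq. K3PO4 (destroys residual B–H); then 9, PdCl2(dppf) (5 mol %), DMF, 50 °C
Reagents that add atoms: 9-borabicyclo[3.3.1]nonane (9-BBN), B1C2CCCC1CCC2 (its boron unit is held in 10 only; it gives one hydrogen to 11)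
Why: Hydroboration then B-alkyl Suzuki–Miyaura coupling sets the D–A bridge and brings in ring A with fluorine and formyl already in place. The borane is made before the aldehyde is added and excess hydride is quenched, so only the tolerant cross-coupling sees the carbonyl; the C–F bond does not undergo oxidative addition.

Step 6
Reactants: 11 4-{2-[3-(2-(benzyloxy)-5-{2-[4-(tetrahydro-2H-pyran-2-yloxy)phenyl]ethyl}phenoxy)phenyl]ethyl}-2-fluorobenzaldehyde (racemic)
Product: 12 4-{2-[3-(2-(benzyloxy)-5-[2-(4-hydroxyphenyl)ethyl]phenoxy)phenyl]ethyl}-2-fluorobenzaldehyde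
Conditions: 1 M aq. HCl, THF, rt
Reagents that add atoms: none
Why: Acid-catalysed hydrolysis of the aryl tetrahydropyranyl acetal; the benzyl ether, aryl fluoride and aldehyde are inert to dilute aqueous acid at room temperature, so only the ring B phenol is freed.

Step 7
Reactants: 12 4-{2-[3-(2-(benzyloxy)-5-[2-(4-hydroxyphenyl)ethyl]phenoxy)phenyl]ethyl}-2-fluorobenzaldehyde
Product: 13 macrocyclic aldehyde (19-membered ring A–O–B–CH2CH2–C–O–D–CH2CH2–A; CHO at ring A C1, OBn at ring C C4)
Conditions: Cs2CO3 (5 equiv), 4 Å MS, dry degassed DMSO, 90 °C, syringe-pump addition of 12 to a final 2 mM, Ar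
Reagents that add atoms: none
Why: Cs2CO3 deprotonates the only free phenol (ring B), and the phenoxide adds to C6 of ring A, the fluorine-bearing carbon ortho to the formyl group, giving a Meisenheimer anion whose charge is delocalised onto the formyl oxygen; loss of fluoride restores aromaticity and leaves the A–O–B ether. The closest known reaction type is the intramolecular SNAr macroetherification of phenoxides onto fluoroarenes with an ortho acceptor, together with the routine intermolecular arylation of phenols by 2-fluorobenzaldehydes. The one ring formed is 19-membered and closes by addition of the tethered nucleophile to a trigonal ring carbon with the breaking C–F bond outside the new ring (formally exo-trig); at this size there is no stereoelectronic barrier and the outcome depends on effective molarity, which slow addition to high dilution is meant to secure, helped by the weakly ion-paired caesium phenoxide. No stereocentre is created. Site selectivity at the electrophile is secured because C6 is the only activated, fluoride-bearing carbon; chemoselectivity at the nucleophile is secured because ring B carries the only free phenol, the ring C oxygen being benzylated. The aldehyde has no enolisable hydrogen and, in dry degassed DMSO with carbonate as base, should neither condense nor disproportionate.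

Step 8
Reactants: 13 macrocyclic aldehyde
Product: 15 macrocyclic phenol (OH at ring A C1; OBn at ring C C4), via aryl formate 14 (not isolated)
Conditions: mCPBA, CH2Cl2, 0 °C to rt; then K2CO3 (cat.), MeOH, rt
Reagents that add atoms: 3-chloroperbenzoic acid (mCPBA), O=C(OO)c1cccc(Cl)c1
Why: Dakin-type Baeyer–Villiger oxidation; in the peracid adduct the ring A aryl group, enriched by the ortho aryloxy oxygen and the para alkyl group, migrates to oxygen to give formate 14, which catalytic carbonate in methanol transesterifies to the phenol.

Step 9
Reactants: 15 macrocyclic phenol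
Product: 16 macrocyclic methyl ether (OMe at ring A C1; OBn at ring C C4)
Conditions: MeI, K2CO3, DMF, rt
Reagents that add atoms: iodomethane, CI
Why: Williamson O-methylation of the only free phenol; every other oxygen is already an ether.

Step 10
Reactants: 16 macrocyclic methyl ether
Product: 17 target macrocycle (OMe at ring A C1; OH at ring C C4)
Conditions: H2 (1 atm), Pd/C (10 wt %), EtOAc/EtOH, rt
Reagents that add atoms: none
Why: Hydrogenolysis of the aryl benzyl ether; the methyl ether, the diaryl ethers and the ethano bridges are stable, and no reducible group remains.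

## Compound list

1 | 4-(benzyloxy)-3-hydroxybenzaldehyde | O=Cc1ccc(OCc2ccccc2)c(O)c1 | starting material
2 | 1-chloro-3-iodobenzene | Clc1cccc(I)c1 | starting material
3 | 4-(benzyloxy)-3-(3-chlorophenoxy)benzaldehyde | O=Cc1ccc(OCc2ccccc2)c(Oc2cccc(Cl)c2)c1 | intermediate
4 | 1-(benzyloxy)-2-(3-chlorophenoxy)-4-ethenylbenzene | C=Cc1ccc(OCc2ccccc2)c(Oc2cccc(Cl)c2)c1 | intermediate
5 | 2-(4-bromophenoxy)tetrahydro-2H-pyran (racemic) | Brc1ccc(OC2CCCCO2)cc1 | starting material
6 | 9-{2-[4-(benzyloxy)-3-(3-chlorophenoxy)phenyl]ethyl}-9-borabicyclo[3.3.1]nonane | Clc1cccc(Oc2cc(CCB3C4CCCC3CCC4)ccc2OCc2ccccc2)c1 | intermediate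
7 | 2-(4-{2-[4-(benzyloxy)-3-(3-chlorophenoxy)phenyl]ethyl}phenoxy)tetrahydro-2H-pyran (racemic) | Clc1cccc(Oc2cc(CCc3ccc(OC4CCCCO4)cc3)ccc2OCc2ccccc2)c1 | intermediate
8 | 2-(4-{2-[4-(benzyloxy)-3-(3-ethenylphenoxy)phenyl]ethyl}phenoxy)tetrahydro-2H-pyran (racemic) | C=Cc1cccc(Oc2cc(CCc3ccc(OC4CCCCO4)cc3)ccc2OCc2ccccc2)c1 | intermediate
9 | 4-bromo-2-fluorobenzaldehyde | O=Cc1ccc(Br)cc1F | starting material
10 | 9-{2-[3-(2-(benzyloxy)-5-{2-[4-(tetrahydro-2H-pyran-2-yloxy)phenyl]ethyl}phenoxy)phenyl]ethyl}-9-borabicyclo[3.3.1]nonane (racemic) | B1(CCc2cccc(Oc3cc(CCc4ccc(OC5CCCCO5)cc4)ccc3OCc3ccccc3)c2)C6CCCC1CCC6 | intermediate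
11 | 4-{2-[3-(2-(benzyloxy)-5-{2-[4-(tetrahydro-2H-pyran-2-yloxy)phenyl]ethyl}phenoxy)phenyl]ethyl}-2-fluorobenzaldehyde (racemic) | O=Cc1ccc(CCc2cccc(Oc3cc(CCc4ccc(OC5CCCCO5)cc4)ccc3OCc3ccccc3)c2)cc1F | intermediate
12 | 4-{2-[3-(2-(benzyloxy)-5-[2-(4-hydroxyphenyl)ethyl]phenoxy)phenyl]ethyl}-2-fluorobenzaldehyde | O=Cc1ccc(CCc2cccc(Oc3cc(CCc4ccc(O)cc4)ccc3OCc3ccccc3)c2)cc1F | intermediate
13 | macrocyclic aldehyde (19-membered ring; CHO at ring A C1, OBn at ring C C4) | O=Cc1ccc2cc1Oc1ccc(cc1)CCc1ccc(OCc3ccccc3)c(c1)Oc1cccc(c1)CC2 | intermediate
14 | macrocyclic aryl formate (OCHO at ring A C1, OBn at ring C C4) | O=COc1ccc2cc1Oc1ccc(cc1)CCc1ccc(OCc3ccccc3)c(c1)Oc1cccc(c1)CC2 | intermediate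
15 | macrocyclic phenol (OH at ring A C1, OBn at ring C C4) | Oc1ccc2cc1Oc1ccc(cc1)CCc1ccc(OCc3ccccc3)c(c1)Oc1cccc(c1)CC2 | intermediate
16 | macrocyclic methyl ether (OMe at ring A C1, OBn at ring C C4) | COc1ccc2cc1Oc1ccc(cc1)CCc1ccc(OCc3ccccc3)c(c1)Oc1cccc(c1)CC2 | intermediate
17 | CNP0132125.0 (OMe at ring A C1, OH at ring C C4) | COc1ccc2cc1Oc1ccc(cc1)CCc1ccc(O)c(c1)Oc1cccc(c1)CC2 | target

## Step count and risks

Total steps: 10. Longest linear sequence: 10 (from 1; building blocks 2, 5 and 9 are commercial).

**Step 7 (key step).** The formyl group is only a moderate activator and the para alkyl group works slightly against it. At the long reaction times that high dilution imposes, substitution may be slow enough for intermolecular etherification (oligomers) and base-induced degradation of the aldehyde to compete. Fallback: copper-catalysed intramolecular Ullmann etherification, which does not depend on the acceptor strength of the formyl group.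
- It sets out from 8. Borane 10 is made as in step 5 and coupled with 2-bromo-4-iodobenzaldehyde (the C–I bond reacting first) to give the ortho-bromo aldehyde F1 (11 with Br in place of F).
- Aqueous HCl in THF frees the bromo phenol F2.
- CuI, N,N-dimethylglycine and Cs2CO3 in dioxane at 100 °C under high dilution close the same C6–O bond, and the route is rejoined at 13.

**Step 4.** Oxidative addition to the unactivated ring D chloride may be sluggish, and at 90 °C the product styrene may be consumed by Heck-type coupling or polymerisation. Fallback: an iodide/bromide pair replaces the bromide/chloride pair, so that the vinylation is performed on an aryl bromide.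
- It sets out from 1. Ullmann coupling with 1-bromo-3-iodobenzene gives 4-(benzyloxy)-3-(3-bromophenoxy)benzaldehyde F3.
- Methylenation gives 1-(benzyloxy)-2-(3-bromophenoxy)-4-ethenylbenzene F4.
- 9-BBN gives the bromo alkylborane F5, which is coupled at room temperature with 2-(4-iodophenoxy)tetrahydro-2H-pyran to give the bromo bibenzyl F6 (7 with Br in place of Cl).
- Vinylation of F6 with Pd(PPh3)4, K2CO3 and the vinylboronate rejoins the route at 8.

**Step 5.** Residual boron hydride, or hydride transfer from the alkylborane, may reduce the aldehyde of 9 or of 11 during the coupling. Fallback: the formyl group travels masked. It sets out from 8: borane 10 is coupled with 2-(4-bromo-2-fluorophenyl)-1,3-dioxolane to give the dioxolane F7, and a single treatment with aqueous HCl in THF removes both acetals and rejoins the route at 12, with 11 bypassed.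

**Step 8.** In the peracid adduct, hydride migration may compete with aryl migration and lead to the carboxylic acid, since ring A has only one oxygen donor ortho to the formyl group. Fallback: the Baeyer–Villiger step is run on a methyl ketone, where aryl migration has no such competitor.
- It sets out from 13. MeMgBr gives the racemic 1-arylethanol F8.
- Dess–Martin periodinane gives the aryl methyl ketone F9.
- mCPBA gives the aryl acetate F10.
- K2CO3 in MeOH rejoins the route at 15.

**Step 1.** The phenol is hindered by the ortho benzyloxy group and made less nucleophilic by the formyl group, so conversion may stall before the iodide is consumed. Fallback: oxidative Chan–Lam coupling of 1 with (3-chlorophenyl)boronic acid (Cu(OAc)2, pyridine, 4 Å MS, CH2Cl2, air), which sets out from 1, gives 3 directly and makes no new compound (F0).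

## Further compounds

F1 | step 7 | 2-bromo-4-{2-[3-(2-(benzyloxy)-5-{2-[4-(tetrahydro-2H-pyran-2-yloxy)phenyl]ethyl}phenoxy)phenyl]ethyl}benzaldehyde (racemic) | O=Cc1ccc(CCc2cccc(Oc3cc(CCc4ccc(OC5CCCCO5)cc4)ccc3OCc3ccccc3)c2)cc1Br
F2 | step 7 | 2-bromo-4-{2-[3-(2-(benzyloxy)-5-[2-(4-hydroxyphenyl)ethyl]phenoxy)phenyl]ethyl}benzaldehyde | O=Cc1ccc(CCc2cccc(Oc3cc(CCc4ccc(O)cc4)ccc3OCc3ccccc3)c2)cc1Br
F3 | step 4 | 4-(benzyloxy)-3-(3-bromophenoxy)benzaldehyde | O=Cc1ccc(OCc2ccccc2)c(Oc2cccc(Br)c2)c1
F4 | step 4 | 1-(benzyloxy)-2-(3-bromophenoxy)-4-ethenylbenzene | C=Cc1ccc(OCc2ccccc2)c(Oc2cccc(Br)c2)c1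
F5 | step 4 | 9-{2-[4-(benzyloxy)-3-(3-bromophenoxy)phenyl]ethyl}-9-borabicyclo[3.3.1]nonane | Brc1cccc(Oc2cc(CCB3C4CCCC3CCC4)ccc2OCc2ccccc2)c1
F6 | step 4 | 2-(4-{2-[4-(benzyloxy)-3-(3-bromophenoxy)phenyl]ethyl}phenoxy)tetrahydro-2H-pyran (racemic) | Brc1cccc(Oc2cc(CCc3ccc(OC4CCCCO4)cc3)ccc2OCc2ccccc2)c1
F7 | step 5 | 2-[4-{2-[3-(2-(benzyloxy)-5-{2-[4-(tetrahydro-2H-pyran-2-yloxy)phenyl]ethyl}phenoxy)phenyl]ethyl}-2-fluorophenyl]-1,3-dioxolane (racemic) | Fc1cc(CCc2cccc(Oc3cc(CCc4ccc(OC5CCCCO5)cc4)ccc3OCc3ccccc3)c2)ccc1C1OCCO1
F8 | step 8 | macrocyclic 1-arylethanol (CH(OH)CH3 at ring A C1, OBn at ring C C4; racemic) | CC(O)c1ccc2cc1Oc1ccc(cc1)CCc1ccc(OCc3ccccc3)c(c1)Oc1cccc(c1)CC2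
F9 | step 8 | macrocyclic aryl methyl ketone (COCH3 at ring A C1, OBn at ring C C4) | CC(=O)c1ccc2cc1Oc1ccc(cc1)CCc1ccc(OCc3ccccc3)c(c1)Oc1cccc(c1)CC2
F10 | step 8 | macrocyclic aryl acetate (OAc at ring A C1, OBn at ring C C4) | CC(=O)Oc1ccc2cc1Oc1ccc(cc1)CCc1ccc(OCc3ccccc3)c(c1)Oc1cccc(c1)CC2
F0 | step 1 | none | none
A1 | alternative 1 | 2-[3-(2-(methanesulfonyloxy)-5-{2-[4-(2-methoxyphenoxy)phenyl]ethyl}phenoxy)phenyl]acetic acid | COc1ccccc1Oc1ccc(CCc2ccc(OS(C)(=O)=O)c(Oc3cccc(CC(O)=O)c3)c2)cc1
A2 | alternative 1 | macrocyclic aryl ketone (C=O on the bridge carbon attached to ring A C4, ring C mesylate) | COc1ccc2cc1Oc1ccc(cc1)CCc1ccc(OS(C)(=O)=O)c(c1)Oc1cccc(c1)CC2=O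
A3 | alternative 2 | 20-membered dibenzyl sulfide (ring D–CH2–S–CH2–ring A, ring C benzyl ether) | COc1ccc2cc1Oc1ccc(cc1)CCc1ccc(OCc3ccccc3)c(c1)Oc1cccc(c1)CSC2
A4 | alternative 2 | 19-membered macrocycle with SCH3 on the ring D benzylic carbon (racemic, ring C benzyl ether) | COc1ccc2cc1Oc1ccc(cc1)CCc1ccc(OCc3ccccc3)c(c1)Oc1cccc(c1)C(SC)C2
A5 | alternative 3 | open bis(bibenzyl) with 3,5-dibromo-4-hydroxyphenyl ring C and 3-hydroxyphenyl ring D | COc1ccc(CCc2cccc(O)c2)cc1Oc1ccc(CCc2cc(Br)c(O)c(Br)c2)cc1
A6 | alternative 3 | monobromo macrocycle (target with Br at ring C C3) | COc1ccc2cc1Oc1ccc(cc1)CCc1cc(Br)c(O)c(c1)Oc1cccc(c1)CC2
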